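## Retrosynthetic overview

1. Target ⇐ acetylation of the C4 carbinol ⇐ catalyst-controlled reduction of the acetyl C=O of an oplopane 1,3-diketone; the C9 ester comes from Mitsunobu inversion of the allylic alcohol.
2. Five-membered ring ⇐ ring contraction of a cadinane 4,5-epoxy-3-ketone by 1,2-acyl shift (C3 moves from C4 to C5; C4/C15 become the acetyl side chain).
3. Six-membered ring B ⇐ C6–C7 closure of a bisabolane-type dienone: the γ-carbon of the carvone ring adds to the side-chain enone (intramolecular vinylogous Mukaiyama–Michael).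
4. Bisabolane-type dienone ⇐ (R)-carvone (ring A, C1), 3-methylbut-1-yne (C7, C8, isopropyl) and (2R)-2-methylbutanoic acid (ester on C2).
5. Ring order: ring A is bought (carvone) → ring B closed (cadinane) → ring A contracted to the cyclopentanone (oplopane).

Assumption: 1, 4, 7 and 18 are bought as the single isomers drawn; bicyclic compounds carry the biogenetic cadinane numbering (ring A C1–C6 with Me-15 on C4; ring B C1, C6–C10 with isopropyl on C7 and C14 on C10; after contraction the five-membered ring is C1–C2–C3–C5–C6 and C4/C15 are the side chain on C5).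

## Route

Step 1
Reactants: 1 (R)-carvone
Product: 3 trans-6-hydroxycarvone, via lithium α′-enolate 2 (not isolated)
Conditions: LDA, THF, −78 °C; Davis oxaziridine, −78 °C; 1 M HCl quench
Reagents that add atoms: 2-(benzenesulfonyl)-3-phenyloxaziridine, O=S(=O)(c1ccccc1)N1OC1c1ccccc1
Why: Kinetic α′-deprotonation gives the cross-conjugated enolate 2, and Davis enolate hydroxylation occurs on the face anti to the neighbouring isopropenyl group, so the new centre is trans (6S).

Step 2
Reactants: 3 trans-6-hydroxycarvone; 4 (2R)-2-methylbutanoic acid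
Product: 5 cis-6-acyloxycarvone
Conditions: PPh3, DIAD, THF, 0 °C → rt
Reagents that add atoms: none
Why: Mitsunobu esterification proceeds with SN2 inversion at the carbinol carbon α to the ketone, turning the trans alcohol into the cis ester with the C2 configuration of the target and blocking the α′ position for step 6.

Step 3
Reactants: 5 cis-6-acyloxycarvone
Product: 6 enal
Conditions: SeO2 (1.5 equiv), 1,4-dioxane, 80 °C
Reagents that add atoms: selenium dioxide, O=[Se]=O
Why: Riley-type SeO2 allylic oxidation (ene reaction, then [2,3]-shift) attacks the methyl group of the 1,1-disubstituted alkene rather than the allylic methine and runs on to the 2-substituted acrolein.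

Step 4
Reactants: 6 enal; 7 3-methylbut-1-yne
Product: 10 dienol (C9 epimers), via alkenylzirconocene chloride 8 (not isolated), via alkenyl(methyl)zinc 9 (not isolated)
Conditions: 7, Cp2Zr(H)Cl, CH2Cl2, rt; Me2Zn, −65 °C; then 6, 0 °C; aq. NH4Cl
Reagents that add atoms: none
Why: Hydrozirconation of 7 (syn, terminal Zr, hence E), Zr→Zn transmetalation and 1,2-addition of the alkenylzinc to the aldehyde (Wipf alkenylation) spare the ketone and the ester; the new carbinol centre is not controlled and is erased in step 5.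

Step 5
Reactants: 10 dienol
Product: 11 cross-conjugated dienone
Conditions: Dess–Martin periodinane, pyridine, CH2Cl2, 0 °C → rt
Reagents that add atoms: none
Why: Dess–Martin oxidation of the bis-allylic alcohol gives the dienone under neutral conditions that leave the α-acyloxy ketone stereocentre untouched.

Step 6
Reactants: 11 cross-conjugated dienone
Product: 13 cadinatrienone silyl dienol ether, via ring-A silyl dienol ether 12 (not isolated)
Conditions: TIPSOTf (1.2 equiv), i-Pr2NEt (1.5 equiv), CH2Cl2, −78 → −20 °C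
Reagents that add atoms: triisopropylsilyl trifluoromethanesulfonate, CC(C)[Si](OS(=O)(=O)C(F)(F)F)(C(C)C)C(C)C
Why: Soft enolisation gives the linear dienol ether 12 (γ-deprotonation, because C2 is tertiary and acyloxy-substituted), and its γ-carbon C6 adds to C7 of the silyl-activated enone in an intramolecular vinylogous Mukaiyama–Michael addition through a chair-like six-membered transition state (E-enone, isopropyl equatorial → 7R; trans fusion → 6S, with C6 still epimerisable as the γ-carbon so the all-equatorial isomer is also the thermodynamic one), the silyl group ending on the C9 oxygen.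

Step 7
Reactants: 13 cadinatrienone silyl dienol ether
Product: 14 4,5-epoxy ketone
Conditions: t-BuOOH (decane), DBU, CH2Cl2, 0 °C
Reagents that add atoms: tert-butyl hydroperoxide, CC(C)(C)OO
Why: Weitz–Scheffer nucleophilic epoxidation: tert-butylperoxide adds axially (anti to H-6) to C5 of the only electron-poor alkene and closes to the 4R,5R epoxide, whose configuration is not carried forward, while the electron-rich silyloxydiene is inert.

Step 8
Reactants: 14 4,5-epoxy ketone
Product: 16 oplopane triketone, via ring-contracted silyl dienol ether 15 (not isolated)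
Conditions: BF3·OEt2, CH2Cl2, −78 → −20 °C; then TBAF, AcOH, THF, 0 °C
Reagents that add atoms: none
Why: Lewis-acid-promoted 1,2-acyl shift of an α,β-epoxy ketone (House–Meinwald-type rearrangement): the epoxide opens at C5, away from the carbonyl, and the C3 acyl carbon migrates from C4 to C5 with ring contraction (the only other migrating candidate on quaternary C4 is the poorly migrating methyl); C4 becomes the acetyl carbonyl, C5 equilibrates through the enol to the trans (5R) isomer and fluoride then frees the C9 ketone.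

Step 9
Reactants: 16 oplopane triketone
Product: 17 9-epi allylic alcohol
Conditions: NaBH4, CeCl3·7H2O, Et3N (1.1 equiv), MeOH–THF, −78 °C
Reagents that add atoms: none
Why: Luche 1,2-reduction: the 1,3-diketone is held as its cerium/ammonium diketonate and is not attacked, and hydride adds axially to the 2-methylenecyclohexanone (that face carries only H-1 and H-7) to give the equatorial 9R alcohol.

Step 10
Reactants: 17 9-epi allylic alcohol; 18 (2E)-3-methylpent-2-enoic acid
Product: 19 diester diketone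
Conditions: PPh3, DIAD, toluene, 0 °C → rt
Reagents that add atoms: none
Why: Mitsunobu esterification with SN2 inversion at C9 converts the equatorial 9R alcohol into the axial 9S ester of the target, the carboxylic acid being far more acidic than the diketone.

Step 11
Reactants: 19 diester diketone
Product: 20 β-hydroxy ketone
Conditions: RuCl(TsDPEN)(p-cymene) (2 mol %, the enantiomer that gives the 4S alcohol), HCO2H–Et3N (5:2), CH2Cl2, rt
Reagents that add atoms: none
Why: Noyori–Ikariya asymmetric transfer hydrogenation of a 1,3-diketone stops at the β-hydroxy ketone: the methyl ketone is reduced under catalyst control (4S), the ring ketone flanked by two substituted carbons is left, and C5 stays the trans (5R) epimer through enolisation (dynamic kinetic resolution).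

Step 12
Reactants: 20 β-hydroxy ketone
Product: 21 target CNP0289166.2
Conditions: Ac2O, pyridine, DMAP (cat.), CH2Cl2, 0 °C
Reagents that add atoms: acetic anhydride, CC(=O)OC(C)=O
Why: DMAP-catalysed acylation of the secondary alcohol, kept cold and short so that the β-acetoxy ketone does not eliminate.

## Compound list

1 | (R)-carvone, (5R)-2-methyl-5-(prop-1-en-2-yl)cyclohex-2-en-1-one | CC(=C)[C@@H]1CC=C(C)C(=O)C1 | starting material
2 | lithium (3R)-6-methyl-3-(prop-1-en-2-yl)cyclohexa-1,5-dien-1-olate (kinetic α′-enolate of 1) | [Li+].CC(=C)[C@@H]1CC=C(C)C([O-])=C1 | intermediate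
3 | (5S,6S)-6-hydroxy-2-methyl-5-(prop-1-en-2-yl)cyclohex-2-en-1-one (trans-6-hydroxycarvone) | CC(=C)[C@@H]1CC=C(C)C(=O)[C@H]1O | intermediate
4 | (2R)-2-methylbutanoic acid | CC[C@@H](C)C(=O)O | starting material
5 | (1R,6S)-3-methyl-2-oxo-6-(prop-1-en-2-yl)cyclohex-3-en-1-yl (2R)-2-methylbutanoate (ester cis to isopropenyl) | CC(=C)[C@@H]1CC=C(C)C(=O)[C@@H]1OC(=O)[C@H](C)CC | intermediate
6 | (1R,6S)-3-methyl-2-oxo-6-(3-oxoprop-1-en-2-yl)cyclohex-3-en-1-yl (2R)-2-methylbutanoate | O=CC(=C)[C@@H]1CC=C(C)C(=O)[C@@H]1OC(=O)[C@H](C)CC | intermediate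
7 | 3-methylbut-1-yne | CC(C)C#C | starting material
8 | chlorobis(cyclopentadienyl)[(1E)-3-methylbut-1-en-1-yl]zirconium | CC(C)/C=C/[Zr](Cl)(C1C=CC=C1)C1C=CC=C1 | intermediate
9 | methyl[(1E)-3-methylbut-1-en-1-yl]zinc | CC(C)/C=C/[Zn]C | intermediate
10 | (1R,6S)-6-[(4E)-3-hydroxy-6-methylhepta-1,4-dien-2-yl]-3-methyl-2-oxocyclohex-3-en-1-yl (2R)-2-methylbutanoate (both carbinol epimers) | CC(C)/C=C/C(O)C(=C)[C@@H]1CC=C(C)C(=O)[C@@H]1OC(=O)[C@H](C)CC | intermediate
11 | (1R,6S)-3-methyl-6-[(4E)-6-methyl-3-oxohepta-1,4-dien-2-yl]-2-oxocyclohex-3-en-1-yl (2R)-2-methylbutanoate | CC(C)/C=C/C(=O)C(=C)[C@@H]1CC=C(C)C(=O)[C@@H]1OC(=O)[C@H](C)CC | intermediate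
12 | (1R,6S)-3-methyl-6-[(4E)-6-methyl-3-oxohepta-1,4-dien-2-yl]-2-{[tri(propan-2-yl)silyl]oxy}cyclohexa-2,4-dien-1-yl (2R)-2-methylbutanoate | CC(C)/C=C/C(=O)C(=C)[C@@H]1C=CC(C)=C(O[Si](C(C)C)(C(C)C)C(C)C)[C@@H]1OC(=O)[C@H](C)CC | intermediate
13 | (1S,2R,6S,7R)-3-oxo-9-{[tri(propan-2-yl)silyl]oxy}cadina-4,8,10(14)-trien-2-yl (2R)-2-methylbutanoate (trans-fused) | C=C1[C@@H]2[C@H](C=C(C)C(=O)[C@@H]2OC(=O)[C@H](C)CC)[C@@H](C(C)C)C=C1O[Si](C(C)C)(C(C)C)C(C)C | intermediate
14 | (1S,2R,4R,5R,6R,7R)-4,5-epoxy-3-oxo-9-{[tri(propan-2-yl)silyl]oxy}cadina-8,10(14)-dien-2-yl (2R)-2-methylbutanoate | C=C1[C@@H]2[C@H]([C@H]3O[C@@]3(C)C(=O)[C@@H]2OC(=O)[C@H](C)CC)[C@@H](C(C)C)C=C1O[Si](C(C)C)(C(C)C)C(C)C | intermediate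
15 | (1S,2R,5R,6R,7R)-3,4-dioxo-9-{[tri(propan-2-yl)silyl]oxy}oplopa-8,10(14)-dien-2-yl (2R)-2-methylbutanoate (C5 epimerisable, drawn trans) | C=C1[C@@H]2[C@H]([C@H](C(C)=O)C(=O)[C@@H]2OC(=O)[C@H](C)CC)[C@@H](C(C)C)C=C1O[Si](C(C)C)(C(C)C)C(C)C | intermediate
16 | (1S,2R,5R,6R,7R)-3,4,9-trioxooplop-10(14)-en-2-yl (2R)-2-methylbutanoate (1,3-diketone, partly enolised) | C=C1[C@@H]2[C@H]([C@H](C(C)=O)C(=O)[C@@H]2OC(=O)[C@H](C)CC)[C@@H](C(C)C)CC1=O | intermediate
17 | (1S,2R,5R,6R,7R,9R)-9-hydroxy-3,4-dioxooplop-10(14)-en-2-yl (2R)-2-methylbutanoate | C=C1[C@@H]2[C@H]([C@H](C(C)=O)C(=O)[C@@H]2OC(=O)[C@H](C)CC)[C@@H](C(C)C)C[C@H]1O | intermediate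
18 | (2E)-3-methylpent-2-enoic acid | CC/C(C)=C/C(=O)O | starting material
19 | (1S,2R,5R,6R,7R,9S)-2-{[(2R)-2-methylbutanoyl]oxy}-3,4-dioxooplop-10(14)-en-9-yl (2E)-3-methylpent-2-enoate | C=C1[C@@H]2[C@H]([C@H](C(C)=O)C(=O)[C@@H]2OC(=O)[C@H](C)CC)[C@@H](C(C)C)C[C@@H]1OC(=O)/C=C(\C)CC | intermediate
20 | (1S,2R,4S,5R,6R,7R,9S)-4-hydroxy-2-{[(2R)-2-methylbutanoyl]oxy}-3-oxooplop-10(14)-en-9-yl (2E)-3-methylpent-2-enoate | C=C1[C@@H]2[C@H]([C@H]([C@H](C)O)C(=O)[C@@H]2OC(=O)[C@H](C)CC)[C@@H](C(C)C)C[C@@H]1OC(=O)/C=C(\C)CC | intermediate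
21 | (1S,2R,4S,5R,6R,7R,9S)-4-acetoxy-2-{[(2R)-2-methylbutanoyl]oxy}-3-oxooplop-10(14)-en-9-yl (2E)-3-methylpent-2-enoate (CNP0289166.2) | C=C1[C@@H]2[C@H]([C@H]([C@H](C)OC(C)=O)C(=O)[C@@H]2OC(=O)[C@H](C)CC)[C@@H](C(C)C)C[C@@H]1OC(=O)/C=C(\C)CC | target

## Step count and risks

Total steps: 12. Longest linear sequence: 12 (1 → 21); 4, 7 and 18 are bought.

Most likely to fail:

**Step 6 (ring B closure).** The enolisation may not be γ-selective. The cross-conjugated dienone also offers its terminal methylene to the ring-A nucleophile (bridged product) and can undergo Nazarov closure. The ring fusion may come out cis. The fallback sets out from 11. Thiophenol with catalytic Et3N adds to C14 and gives the β-phenylthio ketone F1, which leaves the isopropyl-substituted enone as the only acceptor. The same TIPSOTf/i-Pr2NEt cyclisation then gives the bicyclic sulfide F2. One equivalent of Davis oxaziridine gives the sulfoxide F3, and syn-elimination in toluene at 90 °C over CaCO3 restores the 10(14)-alkene. The route is rejoined at 13.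

**Step 8 (ring contraction).** The silyloxydiene may not survive BF3, and the epoxide may open without the acyl shift. The fallback sets out from 14. Aqueous HClO4 in THF opens the epoxide at C5 with inversion and hydrolyses the silyl enol ether, giving the 4,5-diol F4. MsCl in pyridine sulfonylates only the secondary C5 hydroxyl and gives the mesylate F5. Et3Al in CH2Cl2 at −78 °C then triggers a semipinacol rearrangement with 1,2-acyl migration; the equatorial mesylate is antiperiplanar to the C3–C4 bond. The route is rejoined at 16.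

**Step 11 (mono-reduction of the diketone).** The catalyst may not discriminate the two ketones, may over-reduce, or may give poor stereocontrol at C4. The fallback sets out from 19. (R)-Me-CBS with catecholborane at −78 °C reduces both carbonyls, the methyl ketone under reagent control, and gives the 3,4-diol F6. Ac2O in pyridine at −20 °C acetylates the less hindered side-chain carbinol and gives the monoacetate F7. Dess–Martin oxidation of the ring carbinol rejoins the route at 21.

Further compounds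

F1 | step 6 | (1R,6S)-3-methyl-6-[(4E)-6-methyl-3-oxo-1-(phenylsulfanyl)hept-4-en-2-yl]-2-oxocyclohex-3-en-1-yl (2R)-2-methylbutanoate (C10 epimers) | CC(C)/C=C/C(=O)C(CSc1ccccc1)[C@@H]1CC=C(C)C(=O)[C@@H]1OC(=O)[C@H](C)CC
F2 | step 6 | (1S,2R,6S,7R)-3-oxo-14-(phenylsulfanyl)-9-{[tri(propan-2-yl)silyl]oxy}cadina-4,8-dien-2-yl (2R)-2-methylbutanoate (C10 epimers) | C(Sc3ccccc3)C1[C@@H]2[C@H](C=C(C)C(=O)[C@@H]2OC(=O)[C@H](C)CC)[C@@H](C(C)C)C=C1O[Si](C(C)C)(C(C)C)C(C)C
F3 | step 6 | (1S,2R,6S,7R)-3-oxo-14-(phenylsulfinyl)-9-{[tri(propan-2-yl)silyl]oxy}cadina-4,8-dien-2-yl (2R)-2-methylbutanoate (C10 and S epimers) | O=S(c3ccccc3)CC1[C@@H]2[C@H](C=C(C)C(=O)[C@@H]2OC(=O)[C@H](C)CC)[C@@H](C(C)C)C=C1O[Si](C(C)C)(C(C)C)C(C)C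
F4 | step 8 | (1S,2R,4R,5S,6R,7R)-4,5-dihydroxy-3,9-dioxocadin-10(14)-en-2-yl (2R)-2-methylbutanoate | C=C1[C@@H]2[C@H]([C@H](O)[C@@](C)(O)C(=O)[C@@H]2OC(=O)[C@H](C)CC)[C@@H](C(C)C)CC1=O
F5 | step 8 | (1S,2R,4R,5S,6R,7R)-4-hydroxy-5-(methanesulfonyloxy)-3,9-dioxocadin-10(14)-en-2-yl (2R)-2-methylbutanoate | C=C1[C@@H]2[C@H]([C@H](OS(C)(=O)=O)[C@@](C)(O)C(=O)[C@@H]2OC(=O)[C@H](C)CC)[C@@H](C(C)C)CC1=O
F6 | step 11 | (1S,2R,4S,5R,6R,7R,9S)-3,4-dihydroxy-2-{[(2R)-2-methylbutanoyl]oxy}oplop-10(14)-en-9-yl (2E)-3-methylpent-2-enoate (C3 configuration not defined) | C=C1[C@@H]2[C@H]([C@H]([C@H](C)O)C(O)[C@@H]2OC(=O)[C@H](C)CC)[C@@H](C(C)C)C[C@@H]1OC(=O)/C=C(\C)CC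
F7 | step 11 | (1S,2R,4S,5S,6R,7R,9S)-4-acetoxy-3-hydroxy-2-{[(2R)-2-methylbutanoyl]oxy}oplop-10(14)-en-9-yl (2E)-3-methylpent-2-enoate (C3 configuration not defined) | C=C1[C@@H]2[C@H]([C@H]([C@H](C)OC(C)=O)C(O)[C@@H]2OC(=O)[C@H](C)CC)[C@@H](C(C)C)C[C@@H]1OC(=O)/C=C(\C)CC
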